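Ring atoms of the target: C1 = oxirane carbon bearing CH2OBz, C2 = CHOAc, C3 = CHOBz, C4=C5 = ring alkene, C6 = oxirane CH.
Retrosynthesis: the oxirane goes back to a C1=C6 alkene (peracid), the esters are removed, the C2–O bond and the C1=C6 bond go back to an anti SN2′ opening of an oxygen bridge between C3 and C6, and last the two σ-bonds flanking the alkene, C3–C4 and C5–C6, are cut to give furan-3-ylmethyl benzoate and an acetylene equivalent.
Enabling feature: the cis CH=CH unit C4=C5 lies between two ring carbons (C3, C6) that stand 1,4 across the cyclohexene and can be tied by one oxygen, which is the retron of a furan/alkyne Diels–Alder adduct; the bridge (temporary ring) and two sulfonyl groups (activators of the alkyne surrogate) are the helpers, taken out in steps 3 and 4.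
Forward order: the carbocycle is formed in step 2 as a 7-oxabicyclo[2.2.1]heptene, the bridge is opened to the cyclohexene (step 3), the disulfone is turned into C4=C5 (step 4), C3–OH is benzoylated (step 5) and the oxirane is made last (step 6).
Stereochemistry: C3 comes from a bridgehead of the racemic adduct, chosen by a chiral rhodium catalyst (kinetic resolution, so at most half of the adduct is used); C2 from attack of acetate anti to the bridge oxygen; C1 and C6 from peracid attack anti to the C2 acetate.
Key step: step 2

Assumption: the ferrocenyl diphosphine is written as its (R,S)-enantiomer by analogy with its sense on meso oxabicycles; if the sense on 4 is the opposite one, the (S,R)-ligand is used and nothing else changes.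

Step 1
Reactants: 1 furan-3-ylmethanol
Product: 2 furan-3-ylmethyl benzoate
Conditions: BzCl, Et3N, DMAP (cat.), CH2Cl2, 0 °C to rt
Reagents that add atoms: benzoyl chloride, O=C(Cl)c1ccccc1
Why: Acylation of a primary alcohol with an acid chloride (nucleophilic acyl substitution, DMAP catalysis); no stereocenter is involved.

Step 2
Reactants: 2 furan-3-ylmethyl benzoate; 3 (Z)-1,2-bis(phenylsulfonyl)ethene
Product: 4 rac-[(1R,4S,5S,6R)-5,6-bis(phenylsulfonyl)-7-oxabicyclo[2.2.1]hept-2-en-2-yl]methyl benzoate (exo,exo-disulfone)
Conditions: 2 (2 equiv), concentrated in toluene, 45–50 °C, sealed tube, 2–3 d; exo,exo isomer crystallised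
Reagents that add atoms: none
Why: A concerted, thermally allowed suprafacial [4π+2π] cycloaddition joins the two α-carbons of the furan ring of 2 to the two olefinic carbons of the electron-poor disulfone 3, which serves as an acetylene equivalent; the closest known reaction type is the Diels–Alder reaction of furans with 1,2-bis(arylsulfonyl)ethenes. The carbocyclic six-membered ring (the later cyclohexene C1–C6) is closed by this intermolecular cycloaddition, both ring bonds C3–C4 and C5–C6 at once, and the furan oxygen becomes the one-atom bridge between C3 and C6 of a 7-oxabicyclo[2.2.1]heptene. The bridgehead centers C3 and C6 are fixed relative to each other by the bridge (necessarily cis), the sulfonyl-bearing centers C4 and C5 are cis because the Z geometry of 3 is carried over suprafacially, and their exo orientation should result from thermodynamic control, since furan adducts equilibrate by cycloreversion. No regiochemical question arises because 3 is symmetric, and no absolute control is asked of this step: 4 forms as a racemate and the choice of enantiomer is left to the catalyst of step 3. The selectivity the route needs is exo (the endo face of C1=C2 must stay free for step 3), and it is secured by the reversibility of the cycloaddition and by crystallisation of the exo,exo isomer.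

Step 3
Reactants: 4 rac-[(1R,4S,5S,6R)-5,6-bis(phenylsulfonyl)-7-oxabicyclo[2.2.1]hept-2-en-2-yl]methyl benzoate
Product: 5 [(3R,4S,5S,6R)-6-acetoxy-5-hydroxy-3,4-bis(phenylsulfonyl)cyclohex-1-en-1-yl]methyl benzoate
Conditions: [Rh(cod)Cl]2 (2.5 mol%), (R)-1-[(S)-2-(diphenylphosphino)ferrocenyl]ethyldi-tert-butylphosphine (6 mol%), Bu4NI (10 mol%), AcOH (0.55 equiv), Et3N (0.55 equiv), THF, 50–60 °C, stopped near half conversion; unreacted enantiomer of 4 removed by chromatography
Reagents that add atoms: acetic acid, CC(=O)O
Why: Rhodium-catalysed asymmetric ring opening of an oxabicyclic alkene by a carboxylate (anti SN2′ type), used here as a kinetic resolution: in the reacting enantiomer monovalent rhodium inserts from the exo face into the allylic C6–O bond and acetate attacks the unsubstituted alkene carbon C2 from the face opposite the bridge oxygen, so that C2–OAc is set trans to the retained C3–O (now a hydroxyl) and the double bond moves to C1=C6, whereas the same catalyst sense in the other enantiomer would need attack at the fully substituted C1 and leaves it behind.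

Step 4
Reactants: 5 [(3R,4S,5S,6R)-6-acetoxy-5-hydroxy-3,4-bis(phenylsulfonyl)cyclohex-1-en-1-yl]methyl benzoate
Product: 6 [(5R,6R)-6-acetoxy-5-hydroxycyclohexa-1,3-dien-1-yl]methyl benzoate
Conditions: 6% Na(Hg), Na2HPO4, MeOH–THF, −20 °C
Reagents that add atoms: none
Why: Reductive 1,2-elimination of a vicinal disulfone by electron transfer from Na(Hg), the standard unmasking of the bis(sulfonyl)ethene acetylene equivalent, forms C4=C5 without touching a stereocenter, and the free C3 hydroxyl (a poor leaving group, unlike the acyloxy group of a Julia olefination substrate) should not be expelled.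

Step 5
Reactants: 6 [(5R,6R)-6-acetoxy-5-hydroxycyclohexa-1,3-dien-1-yl]methyl benzoate
Product: 7 [(5R,6R)-6-acetoxy-5-(benzoyloxy)cyclohexa-1,3-dien-1-yl]methyl benzoate
Conditions: BzCl, pyridine, DMAP (cat.), CH2Cl2, 0 °C
Reagents that add atoms: benzoyl chloride, O=C(Cl)c1ccccc1
Why: Base-mediated acylation of the secondary allylic alcohol with an acid chloride (nucleophilic acyl substitution, DMAP catalysis) proceeds with retention at C3 and avoids the acid that would aromatise the dienol.

Step 6
Reactants: 7 [(5R,6R)-6-acetoxy-5-(benzoyloxy)cyclohexa-1,3-dien-1-yl]methyl benzoate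
Product: 8 [(1S,4R,5S,6S)-5-acetoxy-4-(benzoyloxy)-7-oxabicyclo[4.1.0]hept-2-en-6-yl]methyl benzoate (target)
Conditions: mCPBA (1.05 equiv), CH2Cl2, aqueous phosphate buffer (pH 7.5), 0 °C
Reagents that add atoms: 3-chloroperoxybenzoic acid (mCPBA), O=C(OO)c1cccc(Cl)c1
Why: Prilezhaev epoxidation with a peracid should take the more nucleophilic trisubstituted C1=C6 bond of the diene from the face opposite the pseudoaxial C2 acetoxy group, which sets C1 and C6 with the oxirane trans to the C2 acetate and cis to the C3 benzoate, in line with peracid epoxidations of related trans-5,6-diacyloxycyclohexa-1,3-dienes.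

Compound list
1 | furan-3-ylmethanol | OCc1ccoc1 | starting material
2 | furan-3-ylmethyl benzoate | O=C(OCc1ccoc1)c1ccccc1 | intermediate
3 | (Z)-1,2-bis(phenylsulfonyl)ethene | O=S(=O)(c1ccccc1)/C=C\S(=O)(=O)c1ccccc1 | starting material
4 | rac-[(1R,4S,5S,6R)-5,6-bis(phenylsulfonyl)-7-oxabicyclo[2.2.1]hept-2-en-2-yl]methyl benzoate, exo,exo (racemate; the enantiomer consumed in step 3 is drawn) | O=C(OCC1=C[C@@H]2O[C@H]1[C@@H](S(=O)(=O)c1ccccc1)[C@H]2S(=O)(=O)c1ccccc1)c1ccccc1 | intermediate
5 | [(3R,4S,5S,6R)-6-acetoxy-5-hydroxy-3,4-bis(phenylsulfonyl)cyclohex-1-en-1-yl]methyl benzoate | CC(=O)O[C@H]1[C@H](O)[C@H](S(=O)(=O)c2ccccc2)[C@H](S(=O)(=O)c2ccccc2)C=C1COC(=O)c1ccccc1 | intermediate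
6 | [(5R,6R)-6-acetoxy-5-hydroxycyclohexa-1,3-dien-1-yl]methyl benzoate | CC(=O)O[C@H]1[C@H](O)C=CC=C1COC(=O)c1ccccc1 | intermediate
7 | [(5R,6R)-6-acetoxy-5-(benzoyloxy)cyclohexa-1,3-dien-1-yl]methyl benzoate | CC(=O)O[C@H]1[C@H](OC(=O)c2ccccc2)C=CC=C1COC(=O)c1ccccc1 | intermediate
8 | [(1S,4R,5S,6S)-5-acetoxy-4-(benzoyloxy)-7-oxabicyclo[4.1.0]hept-2-en-6-yl]methyl benzoate | CC(=O)O[C@H]1[C@H](OC(=O)c2ccccc2)C=C[C@@H]2O[C@@]21COC(=O)c1ccccc1 | target

Total step count: 6
Longest linear sequence: 6 steps (1 to 8)

Steps most likely to fail

Step 3. What may go wrong: the two sulfonyl groups and the substituent on the alkene slow the insertion of rhodium into the bridge C–O bond, the adduct may cyclorevert at the temperature then needed, and the two enantiomers may react at similar rates. The fallback sets out from 4 and comes back at 7; it exchanges the order of unmasking and bridge opening. Na(Hg) with Na2HPO4 in MeOH–THF at −20 °C should convert rac-4 into the diene rac-[(1S,4R)-7-oxabicyclo[2.2.1]hepta-2,5-dien-2-yl]methyl benzoate F1. With benzoic acid (1 equiv, with Et3N, THF, 40 °C) the same rhodium catalyst should then open the bridge of F1 at the unhindered disubstituted double bond in a regiodivergent resolution. The wanted enantiomer keeps the bridge oxygen as a hydroxyl next to the substituted ring carbon and takes benzoate at the neighbouring carbon, giving [(5R,6R)-5-(benzoyloxy)-6-hydroxycyclohexa-1,3-dien-1-yl]methyl benzoate F2; the other enantiomer gives a regioisomeric hydroxy benzoate that is separated. In this variant the oxygen kept from the bridge becomes the C2 oxygen and the benzoate enters at C3, so the two secondary oxygens are acylated in the reverse order. Acetylation of F2 (Ac2O, pyridine, DMAP, 0 °C) gives 7, and step 6 follows.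

Step 4. What may go wrong: under the methoxide-forming amalgam conditions the acetyl group may migrate from the C2 oxygen to the C3 alkoxide, and the allylic carbanion may expel an allylic acyloxy group instead of the sulfinate. The fallback sets out from 5 and comes back at 6; it masks the hydroxyl and uses an aprotic single-electron reductant. Silylation of 5 (Et3SiOSO2CF3, 2,6-lutidine, CH2Cl2, −78 °C) gives [(3R,4S,5S,6R)-6-acetoxy-3,4-bis(phenylsulfonyl)-5-(triethylsilyloxy)cyclohex-1-en-1-yl]methyl benzoate F3. SmI2 with HMPA in THF at −78 °C should convert F3 by reductive elimination into [(5R,6R)-6-acetoxy-5-(triethylsilyloxy)cyclohexa-1,3-dien-1-yl]methyl benzoate F4, and HF·pyridine in THF at 0 °C should free the hydroxyl of F4 and return 6.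

Step 6. What may go wrong: the peracid may attack the disubstituted C4=C5 bond or the face syn to the acetate, and a second epoxidation may follow. The fallback sets out from 7 and comes back at 8; it replaces substrate control by reagent control. A Shi epoxidation is used, with the dioxirane generated from the fructose-derived ketone (or its enantiomer, whichever delivers oxygen to the face anti to the C2 acetate) and KHSO5 at pH 10.5 in MeCN–dimethoxymethane–water at 0 °C. Such dioxiranes prefer the trisubstituted olefin of a conjugated diene. No new compound is made on this path.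

Further compounds
F1 | step 3 | rac-[(1S,4R)-7-oxabicyclo[2.2.1]hepta-2,5-dien-2-yl]methyl benzoate (the enantiomer that leads on is drawn) | O=C(OCC1=C[C@@H]2O[C@H]1C=C2)c1ccccc1
F2 | step 3 | [(5R,6R)-5-(benzoyloxy)-6-hydroxycyclohexa-1,3-dien-1-yl]methyl benzoate | O[C@H]1[C@H](OC(=O)c2ccccc2)C=CC=C1COC(=O)c1ccccc1
F3 | step 4 | [(3R,4S,5S,6R)-6-acetoxy-3,4-bis(phenylsulfonyl)-5-(triethylsilyloxy)cyclohex-1-en-1-yl]methyl benzoate | CC(=O)O[C@H]1[C@H](O[Si](CC)(CC)CC)[C@H](S(=O)(=O)c2ccccc2)[C@H](S(=O)(=O)c2ccccc2)C=C1COC(=O)c1ccccc1
F4 | step 4 | [(5R,6R)-6-acetoxy-5-(triethylsilyloxy)cyclohexa-1,3-dien-1-yl]methyl benzoate | CC(=O)O[C@H]1[C@H](O[Si](CC)(CC)CC)C=CC=C1COC(=O)c1ccccc1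
F0 | step 6 | none | none
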